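The synthesis rests on cutting two bonds of the tetralin (C1 aryl methine, C2 with the sulfated arm, C3 with the hydroxymethyl arm, C4 methylene): C1–C2 and C3–CH2OH. The feature used is the 4-hydroxy group of the pendant guaiacyl ring. It lies para to C1 and lets that carbon be released as the terminus of a para-quinone methide. C3, C2 and the sulfated arm carbon form the C=C–CHO unit of an enal. In a single flask nitromethane adds to C3 through an iminium ion, and the ensuing enamine bonds C2 to C1. This builds the carbocycle and all three stereocentres. The precursor is an (E)-4-arylbut-2-enal with an ortho methoxy(4-hydroxy-3-methoxyphenyl)methyl substituent.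

Key step: step 7

Remark 1: the target is (1S,2R,3R), trans,trans, and is drawn as the free hydrogen sulfate. The sulfate is carried as its sodium salt and protonated only in the last operation; salt 22 is the form to store.
Remark 2: the acetal carbon of the ethoxyethyl group and the benzhydryl carbon up to 13 are uncontrolled stereocentres that are erased later, so they are drawn without configuration.
Remark 3: the benzhydryl oxygen of the key-step precursor is carried as a methyl ether. A free hydroxyl there could add to the enal β-carbon, and the ether also delays release of the quinone methide.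
Remark 4: the catalyst enantiomers are assigned from the usual face-shielding model of diarylprolinol silyl ethers. Both enantiomers are commercial.

Step 1
Reactants: 1 3-(benzyloxy)-4-methoxybenzaldehyde (O-benzylisovanillin)
Product: 2 5-(benzyloxy)-2-bromo-4-methoxybenzaldehyde
Conditions: Br2, NaOAc, AcOH, rt
Reagents that add atoms: bromine, BrBr
Why: Electrophilic aromatic bromination should go para to the benzyloxy group, whose lone pair unlike that of the 4-methoxy group is not drained by the formyl group, which is the usual outcome for 3,4-dialkoxybenzaldehydes and places bromine on the future C4a.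

Step 2
Reactants: 2 5-(benzyloxy)-2-bromo-4-methoxybenzaldehyde; 3 allyltributylstannane
Product: 4 2-allyl-5-(benzyloxy)-4-methoxybenzaldehyde
Conditions: Pd(PPh3)4 (5 mol %), toluene, 110 °C
Reagents that add atoms: none
Why: Stille cross-coupling is helped by the ortho formyl group in the oxidative addition, and the neutral allylstannane, unlike an allylboronate, should leave the aldehyde alone; allylating before the aryl addition also keeps a free benzhydrol away from palladium.

Step 3
Reactants: 5 4-bromo-2-methoxyphenol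
Product: 6 4-bromo-1-(1-ethoxyethoxy)-2-methoxybenzene
Conditions: ethyl vinyl ether, PPTS (cat.), CH2Cl2, rt
Reagents that add atoms: ethyl vinyl ether, C=COCC
Why: Acid-catalysed addition of the phenol to the vinyl ether gives a mixed acetal that tolerates magnesium and leaves in the same mild acid that is needed in step 5; its stereocentre is irrelevant.

Step 4
Reactants: 6 4-bromo-1-(1-ethoxyethoxy)-2-methoxybenzene; 4 2-allyl-5-(benzyloxy)-4-methoxybenzaldehyde
Product: 8 [2-allyl-5-(benzyloxy)-4-methoxyphenyl][4-(1-ethoxyethoxy)-3-methoxyphenyl]methanol, via arylmagnesium bromide 7 (not isolated)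
Conditions: Mg, THF, reflux; then 4, 0 °C; aq NH4Cl
Reagents that add atoms: none
Why: Grignard addition to the aldehyde forms the C1–aryl bond, and the new carbinol centre needs no control because C1 becomes planar in step 7.

Step 5
Reactants: 8 [2-allyl-5-(benzyloxy)-4-methoxyphenyl][4-(1-ethoxyethoxy)-3-methoxyphenyl]methanol
Product: 9 4-{[2-allyl-5-(benzyloxy)-4-methoxyphenyl](methoxy)methyl}-2-methoxyphenol
Conditions: CSA (5 mol %), MeOH, 0 °C → rt; Et3N quench; Et3N-deactivated silica
Reagents that add atoms: methanol, CO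
Why: Transacetalisation frees the phenol and SN1 methanolysis of the doubly donor-stabilised benzhydrol caps the oxygen in one operation, so that no hydroxyl group is left that could add to the enal β-carbon (6-exo oxa-Michael closure to an isochroman) and the ether is a latent leaving group for step 7.

Step 6
Reactants: 9 4-{[2-allyl-5-(benzyloxy)-4-methoxyphenyl](methoxy)methyl}-2-methoxyphenol; 10 (E)-crotonaldehyde
Product: 11 (E)-4-{4-(benzyloxy)-2-[(4-hydroxy-3-methoxyphenyl)(methoxy)methyl]-5-methoxyphenyl}but-2-enal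
Conditions: Hoveyda–Grubbs II (5 mol %), 1,4-benzoquinone (10 mol %), 10 (5 equiv), CH2Cl2, 40 °C
Reagents that add atoms: none
Why: Olefin cross-metathesis of the unhindered allylarene with the electron-poor partner crotonaldehyde should be E-selective and tolerates phenol and ethers, while benzoquinone suppresses double-bond migration by ruthenium hydrides.

Step 7
Reactants: 11 (E)-4-{4-(benzyloxy)-2-[(4-hydroxy-3-methoxyphenyl)(methoxy)methyl]-5-methoxyphenyl}but-2-enal; 12 nitromethane
Product: 15 (1S,2R,3R)-7-(benzyloxy)-1-(4-hydroxy-3-methoxyphenyl)-6-methoxy-3-(nitromethyl)-1,2,3,4-tetrahydronaphthalene-2-carbaldehyde, via nitro aldehyde 13 (not isolated), via quinone methide 14 (not isolated)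
Conditions: (i) (S)-α,α-diphenylprolinol TMS ether (20 mol %), PhCO2H (20 mol %), 12 (5 equiv), MeOH, 0 °C → rt; (ii) evaporate, CH2Cl2 (0.01 M), (R)-α,α-diphenylprolinol TMS ether (30 mol %), (PhO)2PO2H (60 mol %), −20 °C → rt
Reagents that add atoms: none
Why: Proposed new method: in stage (i) the (S)-amine converts enal 11 into an iminium ion, nitronate adds to C3, and hydrolysis gives 13 while the weakly acidic methanol keeps C1 parked as its methyl ether; in stage (ii), with methanol and excess nitromethane stripped off, diphenyl phosphate expels methanol from the para-hydroxybenzhydryl ether, and the enamine of the aldehyde attacks the exocyclic carbon of quinone methide 14, driven by rearomatisation of the pendant ring. The closest known reaction types are iminium-catalysed additions of nitromethane to enals, enamine 1,6-additions to isolable hindered para-quinone methides, amine/acid SN1-type α-alkylations of aldehydes with benzhydrols and cycle-specific two-amine cascades; their merger, and the use of an unhindered quinone methide made in situ, are without precedent. The one new ring (C1, C2, C3, C4, C4a, C8a) closes 6-(enolexo)-exo-trig through a chair-like transition state. C3 is set by the (S)-catalyst, whose CPh2OSi group blocks one face of the s-trans E-iminium ion; C1 is set by relay from C3, since the chair places the nitromethyl group and the pendant ring both equatorial (1,3-cis); C2 ends trans to both neighbours, kinetically through the (R)-amine and thermodynamically because this formyl-bearing centre epimerises through its enamine. A second amine is used because a single enantiomer would hand nucleophile and electrophile to the same face of the C2–C3 unit, which in a ring closed through C4 and C1 puts formyl cis to nitromethyl and works against the all-equatorial chair, whereas the (R)-amine has its open enamine face on the side the chair demands. The step needs C2, not the nitromethyl carbon (which could also close a six-membered ring), external nitronate, the benzhydryl oxygen or a dienamine, to reach C1, and this is secured by the methyl ether cap that delays quinone methide release, by the nitronate-free acidic second stage, by dilution and by the ortho tether of the substrate.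

Step 8
Reactants: 15 (1S,2R,3R)-7-(benzyloxy)-1-(4-hydroxy-3-methoxyphenyl)-6-methoxy-3-(nitromethyl)-1,2,3,4-tetrahydronaphthalene-2-carbaldehyde
Product: 16 4-[(1S,2R,3R)-7-(benzyloxy)-2-(hydroxymethyl)-6-methoxy-3-(nitromethyl)-1,2,3,4-tetrahydronaphthalen-1-yl]-2-methoxyphenol
Conditions: NaBH4, MeOH, 0 °C
Reagents that add atoms: none
Why: Borohydride reduction of the aldehyde spares the nitro group and freezes the epimerisable centre C2 in its trans,trans arrangement.

Step 9
Reactants: 16 4-[(1S,2R,3R)-7-(benzyloxy)-2-(hydroxymethyl)-6-methoxy-3-(nitromethyl)-1,2,3,4-tetrahydronaphthalen-1-yl]-2-methoxyphenol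
Product: 17 {(1S,2R,3R)-7-(benzyloxy)-1-[4-(benzyloxy)-3-methoxyphenyl]-6-methoxy-3-(nitromethyl)-1,2,3,4-tetrahydronaphthalen-2-yl}methanol
Conditions: BnBr (1.05 equiv), K2CO3 (1.2 equiv), acetone, rt
Reagents that add atoms: benzyl bromide, BrCc1ccccc1
Why: Williamson etherification is selective because the phenoxide forms and alkylates fast, whereas the primary alcohol is not deprotonated by carbonate and carbon deprotonation of the nitroalkane is slow.

Step 10
Reactants: 17 {(1S,2R,3R)-7-(benzyloxy)-1-[4-(benzyloxy)-3-methoxyphenyl]-6-methoxy-3-(nitromethyl)-1,2,3,4-tetrahydronaphthalen-2-yl}methanol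
Product: 18 sodium {(1S,2R,3R)-7-(benzyloxy)-1-[4-(benzyloxy)-3-methoxyphenyl]-6-methoxy-3-(nitromethyl)-1,2,3,4-tetrahydronaphthalen-2-yl}methyl sulfate
Conditions: SO3·pyridine, pyridine, rt; aq NaHCO3
Reagents that add atoms: sulfur trioxide–pyridine complex, O=S(=O)([O-])[n+]1ccccc1; sodium hydrogen carbonate, [Na+].OC([O-])=O
Why: O-Sulfation of the only free hydroxyl group with the sulfur trioxide–pyridine complex gives the anionic monoester, which unlike a neutral sulfate diester cannot be displaced by the nitronate oxygen of step 11 (closure to a six-membered cyclic nitronate).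

Step 11
Reactants: 18 sodium {(1S,2R,3R)-7-(benzyloxy)-1-[4-(benzyloxy)-3-methoxyphenyl]-6-methoxy-3-(nitromethyl)-1,2,3,4-tetrahydronaphthalen-2-yl}methyl sulfate
Product: 20 sodium {(1S,2R,3R)-7-(benzyloxy)-1-[4-(benzyloxy)-3-methoxyphenyl]-3-formyl-6-methoxy-1,2,3,4-tetrahydronaphthalen-2-yl}methyl sulfate, via disodium nitronate 19 (not isolated)
Conditions: NaOMe (1.1 equiv), MeOH, 0 °C; then TiCl3, NH4OAc, H2O/MeOH (pH 5–6), rt; brine work-up
Reagents that add atoms: water, O
Why: In the titanium(III) variant of the Nef reaction nitronate 19 is deoxygenated to the imine, which hydrolyses at pH 5–6, so no oxidant meets the electron-rich rings, the sulfate monoester is inert, and C3 keeps its equatorial and more stable configuration.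

Step 12
Reactants: 20 sodium {(1S,2R,3R)-7-(benzyloxy)-1-[4-(benzyloxy)-3-methoxyphenyl]-3-formyl-6-methoxy-1,2,3,4-tetrahydronaphthalen-2-yl}methyl sulfate
Product: 21 sodium {(1S,2R,3R)-7-(benzyloxy)-1-[4-(benzyloxy)-3-methoxyphenyl]-3-(hydroxymethyl)-6-methoxy-1,2,3,4-tetrahydronaphthalen-2-yl}methyl sulfate
Conditions: NaBH4, MeOH, 0 °C
Reagents that add atoms: none
Why: Borohydride reduction of the aldehyde gives the hydroxymethyl arm without touching sulfate, benzyl ethers or stereocentres.

Step 13
Reactants: 21 sodium {(1S,2R,3R)-7-(benzyloxy)-1-[4-(benzyloxy)-3-methoxyphenyl]-3-(hydroxymethyl)-6-methoxy-1,2,3,4-tetrahydronaphthalen-2-yl}methyl sulfate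
Product: 23 [(1S,2R,3R)-7-hydroxy-1-(4-hydroxy-3-methoxyphenyl)-3-(hydroxymethyl)-6-methoxy-1,2,3,4-tetrahydronaphthalen-2-yl]methyl hydrogen sulfate, via sodium salt 22 (not isolated)
Conditions: H2 (1 atm), 10 % Pd/C, MeOH, rt; filter; then HCl (1.0 equiv), H2O/MeCN, 0 °C, freeze-dry, take up in dry MeCN and filter
Reagents that add atoms: none
Why: Catalytic hydrogenolysis removes both aryl benzyl ethers while the primary alkyl sulfate and the ring C–C bonds are inert, and one equivalent of strong acid turns salt 22 into the hydrogen sulfate as drawn.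

Compound list
1 | 3-(benzyloxy)-4-methoxybenzaldehyde | O=Cc1ccc(OC)c(OCc2ccccc2)c1 | starting material
2 | 5-(benzyloxy)-2-bromo-4-methoxybenzaldehyde | O=Cc1cc(OCc2ccccc2)c(OC)cc1Br | intermediate
3 | allyltributylstannane | C=CC[Sn](CCCC)(CCCC)CCCC | starting material
4 | 2-allyl-5-(benzyloxy)-4-methoxybenzaldehyde | O=Cc1cc(OCc2ccccc2)c(OC)cc1CC=C | intermediate
5 | 4-bromo-2-methoxyphenol | COc1cc(Br)ccc1O | starting material
6 | 4-bromo-1-(1-ethoxyethoxy)-2-methoxybenzene (racemic acetal) | CCOC(C)Oc1ccc(Br)cc1OC | intermediate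
7 | [4-(1-ethoxyethoxy)-3-methoxyphenyl]magnesium bromide | CCOC(C)Oc1ccc([Mg]Br)cc1OC | intermediate
8 | [2-allyl-5-(benzyloxy)-4-methoxyphenyl][4-(1-ethoxyethoxy)-3-methoxyphenyl]methanol (mixture of diastereomers) | CCOC(C)Oc1ccc(C(O)c2cc(OCc3ccccc3)c(OC)cc2CC=C)cc1OC | intermediate
9 | 4-{[2-allyl-5-(benzyloxy)-4-methoxyphenyl](methoxy)methyl}-2-methoxyphenol (racemic) | COc1cc(C(OC)c2cc(OCc3ccccc3)c(OC)cc2CC=C)ccc1O | intermediate
10 | (E)-crotonaldehyde | C/C=C/C=O | starting material
11 | (E)-4-{4-(benzyloxy)-2-[(4-hydroxy-3-methoxyphenyl)(methoxy)methyl]-5-methoxyphenyl}but-2-enal (racemic at the ether carbon) | COc1cc(C(OC)c2cc(OCc3ccccc3)c(OC)cc2C/C=C/C=O)ccc1O | intermediate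
12 | nitromethane | C[N+](=O)[O-] | starting material
13 | (3R)-4-{4-(benzyloxy)-2-[(4-hydroxy-3-methoxyphenyl)(methoxy)methyl]-5-methoxyphenyl}-3-(nitromethyl)butanal (both ether epimers) | COc1cc(C(OC)c2cc(OCc3ccccc3)c(OC)cc2C[C@@H](C[N+](=O)[O-])CC=O)ccc1O | intermediate
14 | (3R)-4-{4-(benzyloxy)-5-methoxy-2-[(3-methoxy-4-oxocyclohexa-2,5-dien-1-ylidene)methyl]phenyl}-3-(nitromethyl)butanal | COC1=CC(=Cc2cc(OCc3ccccc3)c(OC)cc2C[C@@H](C[N+](=O)[O-])CC=O)C=CC1=O | intermediate
15 | (1S,2R,3R)-7-(benzyloxy)-1-(4-hydroxy-3-methoxyphenyl)-6-methoxy-3-(nitromethyl)-1,2,3,4-tetrahydronaphthalene-2-carbaldehyde | COc1cc([C@H]2c3cc(OCc4ccccc4)c(OC)cc3C[C@@H](C[N+](=O)[O-])[C@@H]2C=O)ccc1O | intermediate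
16 | 4-[(1S,2R,3R)-7-(benzyloxy)-2-(hydroxymethyl)-6-methoxy-3-(nitromethyl)-1,2,3,4-tetrahydronaphthalen-1-yl]-2-methoxyphenol | COc1cc([C@H]2c3cc(OCc4ccccc4)c(OC)cc3C[C@@H](C[N+](=O)[O-])[C@@H]2CO)ccc1O | intermediate
17 | {(1S,2R,3R)-7-(benzyloxy)-1-[4-(benzyloxy)-3-methoxyphenyl]-6-methoxy-3-(nitromethyl)-1,2,3,4-tetrahydronaphthalen-2-yl}methanol | COc1cc([C@H]2c3cc(OCc4ccccc4)c(OC)cc3C[C@@H](C[N+](=O)[O-])[C@@H]2CO)ccc1OCc1ccccc1 | intermediate
18 | sodium sulfate monoester of 17 | COc1cc([C@H]2c3cc(OCc4ccccc4)c(OC)cc3C[C@@H](C[N+](=O)[O-])[C@@H]2COS(=O)(=O)[O-])ccc1OCc1ccccc1.[Na+] | intermediate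
19 | disodium nitronate of 18 | COc1cc([C@H]2c3cc(OCc4ccccc4)c(OC)cc3C[C@@H](C=[N+]([O-])[O-])[C@@H]2COS(=O)(=O)[O-])ccc1OCc1ccccc1.[Na+].[Na+] | intermediate
20 | sodium {(1S,2R,3R)-7-(benzyloxy)-1-[4-(benzyloxy)-3-methoxyphenyl]-3-formyl-6-methoxy-1,2,3,4-tetrahydronaphthalen-2-yl}methyl sulfate | COc1cc([C@H]2c3cc(OCc4ccccc4)c(OC)cc3C[C@@H](C=O)[C@@H]2COS(=O)(=O)[O-])ccc1OCc1ccccc1.[Na+] | intermediate
21 | sodium {(1S,2R,3R)-7-(benzyloxy)-1-[4-(benzyloxy)-3-methoxyphenyl]-3-(hydroxymethyl)-6-methoxy-1,2,3,4-tetrahydronaphthalen-2-yl}methyl sulfate | COc1cc([C@H]2c3cc(OCc4ccccc4)c(OC)cc3C[C@@H](CO)[C@@H]2COS(=O)(=O)[O-])ccc1OCc1ccccc1.[Na+] | intermediate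
22 | sodium salt of the target | COc1cc([C@H]2c3cc(O)c(OC)cc3C[C@@H](CO)[C@@H]2COS(=O)(=O)[O-])ccc1O.[Na+] | intermediate
23 | [(1S,2R,3R)-7-hydroxy-1-(4-hydroxy-3-methoxyphenyl)-3-(hydroxymethyl)-6-methoxy-1,2,3,4-tetrahydronaphthalen-2-yl]methyl hydrogen sulfate (CNP0184747.1) | COc1cc([C@H]2c3cc(O)c(OC)cc3C[C@@H](CO)[C@@H]2COS(=O)(=O)O)ccc1O | target

Total step count: 13. Longest linear sequence: 12 (steps 1, 2 and 4–13, from 1).

Steps most likely to fail

1. Step 7.
What may go wrong:
- The iminium ion may lose a benzylic γ-proton and drain into a dienamine in stage (i).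
- The quinone methide may be captured by the amines, by liberated methanol or by the phenol of a second molecule faster than C2 reaches it.
- Facial selectivity at C1 in the closure may be poor.

Fallback, known reactions only, setting out from 5, 6 and 3 and returning at 15. The ring is closed at C1–C8a instead.
- Williamson benzylation of 5 (BnBr, K2CO3) gives 1-(benzyloxy)-4-bromo-2-methoxybenzene F1.
- Stille allylation with 3 gives 4-allyl-1-(benzyloxy)-2-methoxybenzene F2.
- Radical nitration–elimination (AgNO2, TEMPO, dioxane, 70 °C) gives 1-(benzyloxy)-2-methoxy-4-[(E)-3-nitroprop-2-en-1-yl]benzene F3.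
- Heck arylation of allyl alcohol with 6 (Pd(OAc)2, Bu4NCl, NaHCO3, DMF) gives 3-[4-(1-ethoxyethoxy)-3-methoxyphenyl]propanal F4.
- The syn-selective enamine Michael addition of aldehyde F4 to nitroalkene F3 uses (S)-α,α-diphenylprolinol TMS ether and 4-nitrophenol in toluene. It should set C2 and C3 in the (2R,3R)-nitro aldehyde acetal F5.
- Aqueous acetic acid in THF removes the acetal to give the (2R,3R)-nitro aldehyde phenol F6.
- DDQ then dehydrogenates the 4-hydroxybenzyl unit to its quinone methide, and the benzyloxy-methoxy ring closes onto it para to its methoxy group. This oxidative Friedel–Crafts cyclisation is familiar from dibenzylbutane lignans. It places the aryl group trans to formyl and gives 15.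

2. Step 11.
What may go wrong:
- The reduction may stall at the oxime stage.
- The amphiphilic salt may be lost by adsorption on hydrated titanium oxide during work-up.

Fallback, setting out from 17 and returning at 22. The Nef reaction is moved ahead of the sulfation and run on neutral material.
- TBDPSCl and imidazole give the silyl ether of 17 F7.
- NaOMe followed by buffered TiCl3 gives the C3 aldehyde F8.
- NaBH4 gives the C3 hydroxymethyl compound F9.
- Benzyl 2,2,2-trichloroacetimidate with catalytic TfOH gives the C3 benzyloxymethyl compound F10. The acidic benzylation avoids base-induced silyl migration between the two primary oxygens.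
- TBAF gives the C2 carbinol F11.
- SO3·pyridine followed by NaHCO3 gives the tribenzyl sodium sulfate F12.
- Hydrogenolysis of all three benzyl ethers over Pd/C gives 22, which is acidified as in step 13.

3. Step 6.
What may go wrong:
- Ruthenium hydrides may move the allyl double bond into conjugation with the ring.
- Turnover with the electron-poor partner may be slow.
- The acid-labile benzhydryl ether may be lost, or the new double bond may migrate, during purification.

Fallback, setting out from 8 and returning at 11. Metathesis is replaced by oxidative cleavage and olefination.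
- NaH and MeI give the benzhydryl methyl ether with the acetal retained F13.
- Lemieux–Johnson cleavage (OsO4 cat., NaIO4, 2,6-lutidine, dioxane/H2O) is safe here because no free guaiacol is present. It gives the arylacetaldehyde F14.
- Wittig olefination with (triphenylphosphoranylidene)acetaldehyde in toluene gives the (E)-enal acetal F15.
- Brief treatment with catalytic CSA in MeOH at 0 °C removes the ethoxyethyl group and gives 11. The methyl ether only exchanges with itself under these conditions.

Further compounds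
F1 | step 7 | 1-(benzyloxy)-4-bromo-2-methoxybenzene | COc1cc(Br)ccc1OCc1ccccc1
F2 | step 7 | 4-allyl-1-(benzyloxy)-2-methoxybenzene | C=CCc1ccc(OCc2ccccc2)c(OC)c1
F3 | step 7 | 1-(benzyloxy)-2-methoxy-4-[(E)-3-nitroprop-2-en-1-yl]benzene | COc1cc(C/C=C/[N+](=O)[O-])ccc1OCc1ccccc1
F4 | step 7 | 3-[4-(1-ethoxyethoxy)-3-methoxyphenyl]propanal | CCOC(C)Oc1ccc(CCC=O)cc1OC
F5 | step 7 | (2R,3R)-3-[4-(benzyloxy)-3-methoxybenzyl]-2-[4-(1-ethoxyethoxy)-3-methoxybenzyl]-4-nitrobutanal | CCOC(C)Oc1ccc(C[C@@H](C=O)[C@H](C[N+](=O)[O-])Cc2ccc(OCc3ccccc3)c(OC)c2)cc1OC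
F6 | step 7 | (2R,3R)-3-[4-(benzyloxy)-3-methoxybenzyl]-2-(4-hydroxy-3-methoxybenzyl)-4-nitrobutanal | COc1cc(C[C@@H](C=O)[C@H](C[N+](=O)[O-])Cc2ccc(OCc3ccccc3)c(OC)c2)ccc1O
F7 | step 11 | tert-butyldiphenylsilyl ether of 17, (1S,2R,3R) | COc1cc([C@H]2c3cc(OCc4ccccc4)c(OC)cc3C[C@@H](C[N+](=O)[O-])[C@@H]2CO[Si](c5ccccc5)(c5ccccc5)C(C)(C)C)ccc1OCc1ccccc1
F8 | step 11 | (1S,2R,3R) C3 aldehyde with C2 silyloxymethyl arm | COc1cc([C@H]2c3cc(OCc4ccccc4)c(OC)cc3C[C@@H](C=O)[C@@H]2CO[Si](c5ccccc5)(c5ccccc5)C(C)(C)C)ccc1OCc1ccccc1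
F9 | step 11 | (1S,2R,3R) C3 hydroxymethyl compound with C2 silyloxymethyl arm | COc1cc([C@H]2c3cc(OCc4ccccc4)c(OC)cc3C[C@@H](CO)[C@@H]2CO[Si](c5ccccc5)(c5ccccc5)C(C)(C)C)ccc1OCc1ccccc1
F10 | step 11 | (1S,2R,3R) C3 benzyloxymethyl compound with C2 silyloxymethyl arm | COc1cc([C@H]2c3cc(OCc4ccccc4)c(OC)cc3C[C@@H](COCc5ccccc5)[C@@H]2CO[Si](c5ccccc5)(c5ccccc5)C(C)(C)C)ccc1OCc1ccccc1
F11 | step 11 | (1S,2R,3R) C2 carbinol with C3 benzyloxymethyl arm | COc1cc([C@H]2c3cc(OCc4ccccc4)c(OC)cc3C[C@@H](COCc5ccccc5)[C@@H]2CO)ccc1OCc1ccccc1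
F12 | step 11 | sodium sulfate monoester of F11 | COc1cc([C@H]2c3cc(OCc4ccccc4)c(OC)cc3C[C@@H](COCc5ccccc5)[C@@H]2COS(=O)(=O)[O-])ccc1OCc1ccccc1.[Na+]
F13 | step 6 | 1-allyl-4-(benzyloxy)-2-{[4-(1-ethoxyethoxy)-3-methoxyphenyl](methoxy)methyl}-5-methoxybenzene | CCOC(C)Oc1ccc(C(OC)c2cc(OCc3ccccc3)c(OC)cc2CC=C)cc1OC
F14 | step 6 | 2-{4-(benzyloxy)-2-{[4-(1-ethoxyethoxy)-3-methoxyphenyl](methoxy)methyl}-5-methoxyphenyl}acetaldehyde | CCOC(C)Oc1ccc(C(OC)c2cc(OCc3ccccc3)c(OC)cc2CC=O)cc1OC
F15 | step 6 | (E)-4-{4-(benzyloxy)-2-{[4-(1-ethoxyethoxy)-3-methoxyphenyl](methoxy)methyl}-5-methoxyphenyl}but-2-enal | CCOC(C)Oc1ccc(C(OC)c2cc(OCc3ccccc3)c(OC)cc2C/C=C/C=O)cc1OC
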